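## Structural features

The target is a hetero-dimer of two polyketide-type rings: a hexasubstituted benzene (an acylphloroglucinol monomethyl ether) and a 6-ethyl-4-hydroxy-5-methyl-2-pyrone, joined by one CH2 between a benzene carbon and C3 of the pyrone. Around the benzene ring the substituents run CH2(pyranyl), OH, prenyl, OH, isobutyryl, OMe, so three oxygens alternate with three different carbon groups and each oxygen has a different pair of neighbours. There is no stereocentre and no stereogenic double bond; the only stereogenic atom in the route is a transient carbinol carbon that is later oxidised. The fragile parts are: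
- the prenyl alkene (hydrogenation, and acid-induced cyclisation onto a flanking phenol to a chromane);
- the 2-pyrone (a lactone and a vinylogous acid that reacts with nucleophiles and strong base);
- the electron-rich phenol ring (oxidation);
- the CH2 bridge between two enolic rings (retro-Michael scrambling while both enols are free).

The real difficulty is regiocontrol on the benzene ring: which oxygen is methylated and which carbon carries which group, something electrophilic substitution of a phloroglucinol cannot decide reliably. The key step exploits the alternation itself. The ring carbons bearing OMe and the acyl group are the two carbons of an ynol ether, the carbon of the OH beside the acyl group is a ketene carbon, and the carbons bearing the CH2 arm, the second oxygen and the future prenyl group are C2, C3 and C4 of a 3-alkoxycyclobutenone. The three oxygens therefore arrive already differentiated as OMe, free OH and a removable ether.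

## Logic of the disconnections

25 to 24: the two O–CH2Ar bonds (on the phenol oxygen between the arm and the prenyl group, and on the pyrone 4-oxygen) are cut last. These two acidic OH groups must stay masked through the ketene chemistry and the sigmatropic step. An acid-labile benzylic ether is chosen so that its removal needs neither hydrogen, which would saturate the prenyl group, nor a boron halide, which would threaten the OMe beside the ketone. The demand is an acid mild enough to spare the prenyl–phenol pair and the CH2 bridge.

24 to 22: the bond from the ring to the prenyl CH2 is cut by a retro-[3,3] shift to an aryl 1,1-dimethylallyl ether. Only one ortho carbon is unsubstituted, so the forward shift can place the prenyl group nowhere else. This replaces C-alkylation of a polyphenol by O-alkylation of a single phenol. The demand is that the concerted shift outruns ionisation of the tertiary ether.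

22 to 21 to 20: the ketone is taken back to the carbinol and then to its silyl ether. An acyl group on the alkyne would reverse the polarisation that the ring synthesis needs, so the acyl carbon is carried as a protected carbinol. The order places the oxidation at a stage where no phenol is free.

20 to 19: the O–C bond of the tertiary allylic ether is cut. The forward step must be a branched-selective O-allylation of the only free phenol.

19 to 9 plus 14: two ring bonds are cut, phenol carbon to carbinol-bearing carbon and OMe carbon to arm-bearing carbon. A hexasubstituted benzene becomes a four-membered ring and an alkyne, joined convergently, with the oxygen pattern fixed by the polarity of the partners. The forward step demands the right (2+2) regiochemistry and the absence of any free OH in either partner.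

9 to 8: the two ether O–C bonds are cut. Both vinylogous acids are capped in one operation, which also locks the CH2 bridge against retro-Michael cleavage.

8 to 3 plus 5 plus a one-carbon electrophile: the two C–CH2 bonds of the bridge are cut. Both rings are enols that are nucleophilic at the carbon between their two oxygens. The demand is an unsymmetrical coupling, met by converting one partner fully into its aminomethyl derivative before the other is added.

3 to 2 to 1: the pyrone bonds C4–C5 and O1–C2 are cut, leading to a symmetrical ketone enol ether and a C3 bis-acyl chloride. Symmetry of 1 removes any regiochemical question.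

5 to 4: hydrolysis of a vinylogous ester; no skeletal change.

14 to 13 to 10 plus 11: the O–Si bond and then the bond from the carbinol carbon to the alkyne are cut. The metal methoxyacetylide is generated from 10 and added to 11; the carbinol centre needs no control.

## Other disconnections considered

Alternative 1: The benzene ring is opened between the prenyl-bearing carbon and one hydroxyl-bearing carbon, which leads back to the pyrone A2 (4-methoxy-3-isobutyryl-6-(4-methylpent-3-enyl)-2-pyrone). In the forward sense Mg(OMe)2 in methanol would open the lactone to a methyl ester and a ketone. The enolate at the CH2 that used to be the first side-chain carbon would then close onto the ester in a carbon Claisen condensation and aromatise to A1. A1 has one free ring CH and could be bridged to 3 through 7, the same chemistry as step 4.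
- In its favour: no protecting groups, the prenyl group is present from the start as part of a saturated chain carbon, and the OMe position is fixed by the pyrone. On step economy this alternative is probably the better of the two.
- Against it: A2 needs C3-acylation of a 4-hydroxypyrone followed by O-methylation of a chelated, hindered enol, where the two ring oxygens compete. The magnesium methoxide step has open side channels (retro-Claisen loss of the isobutyryl group from the tricarbonyl, reclosure to a pyrone, aldol instead of Claisen closure). The final bridging must compete with self-condensation of 3 with 7.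
- Comparison: both plans fix the oxygen pattern by construction, so they are equal on that point. The mechanisms differ (anionic condensation against a neutral pericyclic cascade). The chosen plan is longer but each regiochemical outcome is enforced by a single polarity argument or by blocked positions.

Alternative 2: The pyrone is cut at C4–C5 and O1–C2, back to the arylmethylmalonyl dichloride A4 and the silyl enol ether 2. A4, reacting through its chlorocarbonyl ketene, would acylate 2 at carbon, the enol oxygen would close onto the second acyl chloride, and the diacetate A3 would result; mild deacetylation would finish.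
- In its favour: the ring-forming reaction is the same type as step 2, and the pyrone is made last, so its acidity never needs masking; on that point it is the better plan. Removal of two aryl acetates is at least as mild as the final step chosen here.
- Against it: A4 must be made as a bis-acid chloride in the presence of a prenyl alkene (HCl addition) and an ortho acetoxy group that can be acylated intramolecularly toward a dihydrocoumarin. More important, the fully substituted arene must exist beforehand, and making it by classical phloroglucinol chemistry leaves the oxygen differentiation unsolved.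
- Comparison: structurally it attacks the easy ring late and the hard ring not at all; mechanistically it is an ionic acylation sequence; its step count would depend wholly on the arene synthesis and is unlikely to be lower.

Alternative 3: The pyrone is cut at C3–C4, back to the (Z)-enol ester A6. LiN(SiMe3)2 would deprotonate the CH2 alpha to the enol-ester carbonyl, and the enolate would attack the neighbouring methyl ester in a Dieckmann closure, giving the bis-MOM ether A5 after loss of methoxide; mild acid would then release the target.
- In its favour: the substitution pattern of the pyrone is unambiguous, and methoxymethyl ethers come off under acid comparable to that of the chosen final step, so the two plans are equal there.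
- Against it: enol esters are acyl donors, so the ester enolate can fragment to a ketene and a keto-ester enolate instead of cyclising. The Z geometry of A6 must be secured. Other acidic sites compete (the allylic CH2 of the pentenoate, the isobutyryl methine). Again the hexasubstituted arene, now with a three-carbon acid chain, must be prepared first.
- Comparison: strong-base anionic closure against neutral thermolysis; the hard regiochemical problem is deferred to an arene synthesis that this cut does not address; step economy would be no better.

Key step: step 8

Remarks on the chemistry: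
- The target has no stereocentre. The carbinol carbon carried from 13 to 21 is racemic (one enantiomer drawn) and is erased in step 11.
- The atom mapping of the benzannulation was re-derived and the skeletons of 9, 14 and 19 agree with it. The ring carbonyl oxygen of the cyclobutenone becomes the free phenol, the enol-ether oxygen on C3 becomes the aryl ether, the alkyne oxygen becomes OMe, and the ring CH2 becomes the one unsubstituted arene carbon. By ring numbering the (2+2) adduct is a 4-vinylcyclobut-2-enone.
- 4-Methoxybenzyl is used instead of plain benzyl, and the prenyl group is introduced by a Claisen shift before deprotection rather than by alkylating the free triol.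
- Assumption: 5 reacts through C2 as a carbon nucleophile, as other cyclic 1,3-diones do.

## Route

Step 1
Reactants: 1 pentan-3-one
Product: 2 trimethyl(pent-2-en-3-yloxy)silane (E/Z mixture)
Conditions: TMSCl, Et3N, DMF, 80 °C
Reagents that add atoms: chlorotrimethylsilane, C[Si](C)(C)Cl
Why: Silyl enol ether formation under equilibrating amine conditions; the ketone is symmetrical, so one constitutional isomer forms and the alkene geometry is lost in the pyrone.

Step 2
Reactants: 2 trimethyl(pent-2-en-3-yloxy)silane
Product: 3 6-ethyl-4-hydroxy-5-methyl-2H-pyran-2-one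
Conditions: malonyl dichloride, Et2O, −78 °C → rt
Reagents that add atoms: malonyl dichloride, O=C(Cl)CC(=O)Cl
Why: Pyrone annulation of a silyl enol ether with malonyl dichloride: C-acylation at the enol carbon with loss of TMSCl, lactonisation of the diketone enol oxygen onto the second acyl chloride, then tautomerisation; the ketone carbon becomes C6 (ethyl) and the enol carbon C5 (methyl).

Step 3
Reactants: 4 3-ethoxycyclobut-2-en-1-one
Product: 5 cyclobutane-1,3-dione
Conditions: 1 M aq. HCl, rt; concentrate, crystallise
Reagents that add atoms: water, O
Why: Acid hydrolysis of a vinylogous ester (water adds at C3, ethanol leaves); the dione is a strong vinylogous acid that degrades on storage and is used promptly.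

Step 4
Reactants: 3 6-ethyl-4-hydroxy-5-methyl-2H-pyran-2-one; 5 cyclobutane-1,3-dione
Product: 8 2-[(6-ethyl-4-hydroxy-5-methyl-2-oxo-2H-pyran-3-yl)methyl]-3-hydroxycyclobut-2-en-1-one, via Mannich base 6 (not isolated), via methylidene pyrandione 7 (not isolated)
Conditions: CH2=NMe2+ I− (1.05 equiv), MeCN, rt; then 5 (2 equiv), 50 °C
Reagents that add atoms: N,N-dimethylmethyleneiminium iodide (Eschenmoser's salt), C=[N+](C)C.[I-]
Why: Mannich aminomethylation at the nucleophilic C3 of the 4-hydroxypyrone, elimination of the protonated amine to the 3-methylidene-2,4-dione, then Michael addition of the enol carbon C2 of 5 (methylene bridging of two cyclic dicarbonyl enols); 3 is converted fully to 6 before 5 is added, and 5 is in excess, so 3 cannot add to 7 to give the symmetrical dimer.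

Step 5
Reactants: 8 methylene-bridged bis-enol
Product: 9 3-[(4-methoxybenzyl)oxy]-2-({6-ethyl-4-[(4-methoxybenzyl)oxy]-5-methyl-2-oxo-2H-pyran-3-yl}methyl)cyclobut-2-en-1-one
Conditions: 4-MeOC6H4CH2OH (2.4 equiv), PPh3, DIAD, THF, 0 °C → rt
Reagents that add atoms: 4-methoxybenzyl alcohol, COc1ccc(CO)cc1
Why: Double Mitsunobu O-alkylation of two vinylogous acids; the cyclobutanedione enol is symmetrical and 4-hydroxy-2-pyrones normally alkylate on the 4-oxygen under these conditions; capping both enols removes every OH that could trap a ketene and blocks retro-Michael cleavage of the bridge.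

Step 6
Reactants: 10 chloroacetaldehyde dimethyl acetal; 11 isobutyraldehyde
Product: 13 1-methoxy-4-methylpent-1-yn-3-ol (racemic), via lithium methoxyacetylide 12 (not isolated)
Conditions: Et2NH, n-BuLi (3.1 equiv each), THF, 0 °C; 10, 0 °C; then 11, −78 → 0 °C; H2O
Reagents that add atoms: none
Why: LiNEt2 converts the chloroacetal by two eliminations (methanol, then HCl) and deprotonation into lithium methoxyacetylide, which adds 1,2 to the aldehyde; the carbinol centre forms without control, which is harmless because it is oxidised in step 11; work-up stays non-acidic because alkoxyethynyl carbinols rearrange to unsaturated esters in acid.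

Step 7
Reactants: 13 1-methoxy-4-methylpent-1-yn-3-ol
Product: 14 tert-butyl[(1-methoxy-4-methylpent-1-yn-3-yl)oxy]dimethylsilane (racemic)
Conditions: TBSCl, imidazole, DMF, rt
Reagents that add atoms: tert-butyldimethylsilyl chloride, CC(C)(C)[Si](C)(C)Cl
Why: Imidazole-promoted silylation of a secondary alcohol; the silyl ether removes the OH that the ketenes of step 8 would acylate and it tolerates the thermolysis.

Step 8
Reactants: 9 bis(4-methoxybenzyl) cyclobutenone; 14 silylated methoxyalkyne
Product: 19 3-{[3-(1-{[tert-butyl(dimethyl)silyl]oxy}-2-methylpropyl)-4-hydroxy-2-methoxy-6-[(4-methoxybenzyl)oxy]phenyl]methyl}-6-ethyl-4-[(4-methoxybenzyl)oxy]-5-methyl-2H-pyran-2-one (racemic), via vinylketene 15 (not isolated), via vinylcyclobutenone 16 (not isolated), via dienylketene 17 (not isolated), via cyclohexadienone 18 (not isolated)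
Conditions: 14 (2 equiv), toluene (degassed), 80 → 110 °C, sealed tube
Reagents that add atoms: none
Why: Heating opens 9 by a conrotatory four-electron electrocyclic reaction to the (1-alkoxyvinyl)ketene 15. The ketene C=C of 15 adds (2+2) to the ynol ether 14: the alkyne carbon remote from OMe bonds to the ketene carbonyl carbon and the OMe-bearing carbon bonds to the carbon carrying the pyranylmethyl group, giving the 4-vinylcyclobut-2-enone 16. A second, reversible four-electron opening gives dienylketene 17 with the vinyl group cis to the ketene, and a disrotatory six-electron electrocyclisation closes the six-membered ring between the ketene carbon and the terminal CH2; enolisation of dienone 18 gives phenol 19. The closest known reaction type is the Danheiser benzannulation of a cyclobutenone with an alkoxyalkyne. No stereocentre is created; the carbinol centre comes unchanged from racemic 14 and 16 is only a transient diastereomer mixture. The selectivity needed is the regiochemistry of the (2+2) step, secured by the matched polarisation of ynol ether and ketene, which places OH, masked acyl, OMe, pyranylmethyl, ether oxygen and H in the order of the target. Chemoselectivity rests on the substrate design: both enols of 9 and the carbinol of 14 are capped, so the ketenes meet no hydroxyl until 19 appears, excess 14 keeps ketene capture ahead of acylation of 19, and the electron-rich 4-alkoxypyrone is a poor diene toward an electron-rich alkyne.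

Step 9
Reactants: 19 benzannulation phenol
Product: 20 3-{[3-(1-{[tert-butyl(dimethyl)silyl]oxy}-2-methylpropyl)-2-methoxy-6-[(4-methoxybenzyl)oxy]-4-[(2-methylbut-3-en-2-yl)oxy]phenyl]methyl}-6-ethyl-4-[(4-methoxybenzyl)oxy]-5-methyl-2H-pyran-2-one (racemic)
Conditions: tert-butyl 2-methylbut-3-en-2-yl carbonate, Pd(PPh3)4 (5 mol %), THF, 0 °C
Reagents that add atoms: tert-butyl 2-methylbut-3-en-2-yl carbonate, CC(C)(C)OC(=O)OC(C)(C)C=C
Why: Tsuji–Trost O-allylation of the only free phenol: zerovalent palladium ionises the tertiary allylic carbonate to a 1,1-dimethyl-π-allyl complex, the tert-butoxide released after CO2 loss deprotonates the phenol, and kinetic attack of phenoxide at the more substituted allyl terminus at low temperature gives the tertiary ether.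

Step 10
Reactants: 20 aryl 1,1-dimethylallyl ether silyl ether
Product: 21 3-{[3-(1-hydroxy-2-methylpropyl)-2-methoxy-6-[(4-methoxybenzyl)oxy]-4-[(2-methylbut-3-en-2-yl)oxy]phenyl]methyl}-6-ethyl-4-[(4-methoxybenzyl)oxy]-5-methyl-2H-pyran-2-one (racemic)
Conditions: Bu4NF, AcOH, THF, rt → 40 °C
Reagents that add atoms: none
Why: Fluoride cleavage of the silyl ether, buffered with acetic acid so that the 4-alkoxypyrone sees no strong base and the tertiary allylic ether and the ionisable benzylic alcohol see no strong acid.

Step 11
Reactants: 21 benzylic alcohol
Product: 22 3-{[2-methoxy-6-[(4-methoxybenzyl)oxy]-4-[(2-methylbut-3-en-2-yl)oxy]-3-(2-methylpropanoyl)phenyl]methyl}-6-ethyl-4-[(4-methoxybenzyl)oxy]-5-methyl-2H-pyran-2-one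
Conditions: Dess–Martin periodinane, NaHCO3, CH2Cl2, 0 °C → rt
Reagents that add atoms: none
Why: Dess–Martin oxidation of a hindered secondary benzylic alcohol to the aryl ketone; no phenol is free at this stage, so the electron-rich ring is not oxidised, and NaHCO3 takes up the acetic acid that could ionise the tertiary allylic ether.

Step 12
Reactants: 22 aryl 1,1-dimethylallyl ether ketone
Product: 24 3-{[4-hydroxy-2-methoxy-6-[(4-methoxybenzyl)oxy]-5-(3-methylbut-2-en-1-yl)-3-(2-methylpropanoyl)phenyl]methyl}-6-ethyl-4-[(4-methoxybenzyl)oxy]-5-methyl-2H-pyran-2-one, via ortho-dienone 23 (not isolated)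
Conditions: toluene, PhNEt2 (cat.), 110–120 °C
Reagents that add atoms: none
Why: Aromatic Claisen rearrangement, a [3,3]-sigmatropic shift through a chair transition state into the only unsubstituted ortho carbon, followed by enolisation; allyl inversion turns the tertiary ether into the normal prenyl group, and the regained phenol is held by a hydrogen bond to the neighbouring ketone.

Step 13
Reactants: 24 bis(4-methoxybenzyl) ether of the target
Product: 25 3-{[2,4-dihydroxy-6-methoxy-3-(3-methylbut-2-en-1-yl)-5-(2-methylpropanoyl)phenyl]methyl}-6-ethyl-4-hydroxy-5-methyl-2H-pyran-2-one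
Conditions: TFA (5% v/v), anisole (10 equiv), CH2Cl2, 0 °C
Reagents that add atoms: none
Why: Acidolysis of both 4-methoxybenzyl ethers by an SN1 path, the benzylic cation being taken up by anisole in a Friedel–Crafts alkylation; dilute acid at 0 °C is used because the prenyl alkene beside a phenol would cyclise to a chromane under stronger acid, and no ring carbon of 25 is free to be benzylated.

## Compound list

1 | pentan-3-one | CCC(=O)CC | starting material
2 | trimethyl(pent-2-en-3-yloxy)silane (E/Z mixture; Z drawn) | C/C=C(/CC)O[Si](C)(C)C | intermediate
3 | 6-ethyl-4-hydroxy-5-methyl-2H-pyran-2-one | CCc1oc(=O)cc(O)c1C | intermediate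
4 | 3-ethoxycyclobut-2-en-1-one | CCOC1=CC(=O)C1 | starting material
5 | cyclobutane-1,3-dione (enolised in solution) | O=C1CC(=O)C1 | intermediate
6 | 3-[(dimethylamino)methyl]-6-ethyl-4-hydroxy-5-methyl-2H-pyran-2-one (Mannich base; not isolated) | CCc1oc(=O)c(CN(C)C)c(O)c1C | intermediate
7 | 6-ethyl-5-methyl-3-methylidene-2H-pyran-2,4(3H)-dione (not isolated) | CCC1=C(C)C(=O)C(=C)C(=O)O1 | intermediate
8 | 2-[(6-ethyl-4-hydroxy-5-methyl-2-oxo-2H-pyran-3-yl)methyl]-3-hydroxycyclobut-2-en-1-one | O=C1CC(O)=C1Cc1c(O)c(C)c(CC)oc1=O | intermediate
9 | 3-[(4-methoxybenzyl)oxy]-2-({6-ethyl-4-[(4-methoxybenzyl)oxy]-5-methyl-2-oxo-2H-pyran-3-yl}methyl)cyclobut-2-en-1-one | O=C1CC(OCc2ccc(OC)cc2)=C1Cc1c(OCc2ccc(OC)cc2)c(C)c(CC)oc1=O | intermediate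
10 | chloroacetaldehyde dimethyl acetal | COC(CCl)OC | starting material
11 | isobutyraldehyde | CC(C)C=O | starting material
12 | lithium methoxyacetylide (not isolated) | [Li]C#COC | intermediate
13 | 1-methoxy-4-methylpent-1-yn-3-ol (racemic; one enantiomer drawn) | COC#C[C@H](O)C(C)C | intermediate
14 | tert-butyl[(1-methoxy-4-methylpent-1-yn-3-yl)oxy]dimethylsilane (racemic; one enantiomer drawn) | COC#C[C@H](O[Si](C)(C)C(C)(C)C)C(C)C | intermediate
15 | vinylketene from ring opening of 9 (not isolated) | O=C=C(Cc1c(OCc2ccc(OC)cc2)c(C)c(CC)oc1=O)C(=C)OCc1ccc(OC)cc1 | intermediate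
16 | 4-vinylcyclobut-2-enone (2+2) adduct (diastereomer mixture at the ring carbon; not isolated) | O=C1C([C@H](O[Si](C)(C)C(C)(C)C)C(C)C)=C(OC)C1(Cc1c(OCc2ccc(OC)cc2)c(C)c(CC)oc1=O)C(=C)OCc1ccc(OC)cc1 | intermediate
17 | dienylketene, vinyl cis to the ketene (not isolated) | O=C=C([C@H](O[Si](C)(C)C(C)(C)C)C(C)C)/C(OC)=C(/Cc1c(OCc2ccc(OC)cc2)c(C)c(CC)oc1=O)C(=C)OCc1ccc(OC)cc1 | intermediate
18 | cyclohexa-2,4-dienone before enolisation (not isolated) | O=C1CC(OCc2ccc(OC)cc2)=C(Cc2c(OCc3ccc(OC)cc3)c(C)c(CC)oc2=O)C(OC)=C1[C@H](O[Si](C)(C)C(C)(C)C)C(C)C | intermediate
19 | 3-{[3-(1-{[tert-butyl(dimethyl)silyl]oxy}-2-methylpropyl)-4-hydroxy-2-methoxy-6-[(4-methoxybenzyl)oxy]phenyl]methyl}-6-ethyl-4-[(4-methoxybenzyl)oxy]-5-methyl-2H-pyran-2-one (racemic; one enantiomer drawn) | COc1c(Cc2c(OCc3ccc(OC)cc3)c(C)c(CC)oc2=O)c(OCc2ccc(OC)cc2)cc(O)c1[C@H](O[Si](C)(C)C(C)(C)C)C(C)C | intermediate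
20 | 4-O-(2-methylbut-3-en-2-yl) ether of 19 (racemic; one enantiomer drawn) | COc1c(Cc2c(OCc3ccc(OC)cc3)c(C)c(CC)oc2=O)c(OCc2ccc(OC)cc2)cc(OC(C)(C)C=C)c1[C@H](O[Si](C)(C)C(C)(C)C)C(C)C | intermediate
21 | desilylated benzylic alcohol of 20 (racemic; one enantiomer drawn) | COc1c(Cc2c(OCc3ccc(OC)cc3)c(C)c(CC)oc2=O)c(OCc2ccc(OC)cc2)cc(OC(C)(C)C=C)c1[C@H](O)C(C)C | intermediate
22 | 3-{[2-methoxy-6-[(4-methoxybenzyl)oxy]-4-[(2-methylbut-3-en-2-yl)oxy]-3-(2-methylpropanoyl)phenyl]methyl}-6-ethyl-4-[(4-methoxybenzyl)oxy]-5-methyl-2H-pyran-2-one | COc1c(Cc2c(OCc3ccc(OC)cc3)c(C)c(CC)oc2=O)c(OCc2ccc(OC)cc2)cc(OC(C)(C)C=C)c1C(=O)C(C)C | intermediate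
23 | 6-prenylcyclohexa-2,4-dienone from the [3,3] shift (racemic; not isolated) | O=C1C(CC=C(C)C)C(OCc2ccc(OC)cc2)=C(Cc2c(OCc3ccc(OC)cc3)c(C)c(CC)oc2=O)C(OC)=C1C(=O)C(C)C | intermediate
24 | 3-{[4-hydroxy-2-methoxy-6-[(4-methoxybenzyl)oxy]-5-(3-methylbut-2-en-1-yl)-3-(2-methylpropanoyl)phenyl]methyl}-6-ethyl-4-[(4-methoxybenzyl)oxy]-5-methyl-2H-pyran-2-one | COc1c(Cc2c(OCc3ccc(OC)cc3)c(C)c(CC)oc2=O)c(OCc2ccc(OC)cc2)c(CC=C(C)C)c(O)c1C(=O)C(C)C | intermediate
25 | 3-{[2,4-dihydroxy-6-methoxy-3-(3-methylbut-2-en-1-yl)-5-(2-methylpropanoyl)phenyl]methyl}-6-ethyl-4-hydroxy-5-methyl-2H-pyran-2-one | CCc1oc(=O)c(Cc2c(O)c(CC=C(C)C)c(O)c(C(=O)C(C)C)c2OC)c(O)c1C | target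

## Step count and least certain steps

Total: 13 steps. Longest linear sequence: 10 steps (1, 2, 4, 5, 8, 9, 10, 11, 12, 13, from pentan-3-one).

Step 8 (key step). The alkoxy donor on C3 makes the cyclobutenone a stabilised vinylogous ester, so ring opening may need temperatures at which the vinylketene dimerises before capture. Capture itself is slowed by the branched silyloxy group beside the reacting alkyne carbon, and ketene may acylate the product phenol. The fallback changes the alkyne partner and sets out from 11 and 9. Addition of HC≡CMgBr to 11 would give 4-methylpent-1-yn-3-ol F1, silylated to tert-butyldimethyl[(4-methylpent-1-yn-3-yl)oxy]silane F2. Lithiation with n-BuLi, oxidation of the lithium acetylide with LiOOt-Bu to the ynolate and trapping with TIPSOTf would give the triisopropylsilyl ynol ether F3, a more nucleophilic and heat-tolerant ketenophile. Thermolysis of 9 with F3 would give the phenol with OTIPS in place of OMe F4, and O-allylation as in step 9 would give its 1,1-dimethylallyl ether F5. Unbuffered Bu4NF would remove both silyl groups to the phenol–alcohol F6, and selective phenol methylation (MeI, K2CO3, acetone) would return to the route at 21.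

Step 4. The methylidene dione can be intercepted by unreacted 3 (symmetrical dimer), 8 can be alkylated a second time at the cyclobutanedione carbon, and the strained dione can be opened by liberated amine. The fallback is a stepwise condensation–reduction from 3. Dimethylformamide dimethyl acetal would give the enaminone 3-[(dimethylamino)methylidene]-6-ethyl-5-methyl-2H-pyran-2,4(3H)-dione F7. Exchange with 5 in acetic acid would give the methine-bridged 2-[(6-ethyl-4-hydroxy-5-methyl-2-oxo-2H-pyran-3-yl)methylidene]cyclobutane-1,3-dione F8. Conjugate reduction with Hantzsch ester would return to the route at 8.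

Step 9. Attack of the hindered phenoxide may be slow, and equilibration of the allyl complex may erode the branched selectivity toward the linear prenyl ether, which would rearrange to the wrong (reverse-prenyl) group. The fallback from 19 is copper-catalysed propargylation (3-chloro-3-methylbut-1-yne, CuCl2 cat., DBU, MeCN, 0 °C) to the aryl 1,1-dimethylpropargyl ether F9, then semi-hydrogenation (H2, Pd on CaCO3 poisoned with Pb(OAc)2, quinoline), which returns to the route at 20.

Step 12. The ortho acyl group makes the phenoxide a better leaving group, so ionisation of the tertiary ether (loss of isoprene, or a 1,3-shift to the linear ether) may compete with the concerted shift. The fallback resequences from 20: heating 20 before the ketone exists would give the prenylated phenol silyl ether F10, Bu4NF would give the phenol–alcohol F11, and MnO2 oxidation of the ortho-hydroxybenzylic alcohol would return to the route at 24.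

Step 13. Protonation of the prenyl alkene with capture by a neighbouring phenol (chromane formation), or acid-induced scrambling of the CH2 bridge, may accompany ether cleavage. The fallback removes the ethers before any alkene is present, setting out from 19. Bu4NF would give the phenol–alcohol F12, MnO2 would give the hydroxy ketone F13, and TFA/anisole would give the prenyl-free triol F14. C-prenylation of F14 at its single free ring carbon with prenyl bromide in cold aqueous KOH would reach 25; lower selectivity is expected there because the pyrone enolate competes.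

## Further compounds

F1 | step 8 | 4-methylpent-1-yn-3-ol (racemic) | C#C[C@H](O)C(C)C
F2 | step 8 | tert-butyldimethyl[(4-methylpent-1-yn-3-yl)oxy]silane (racemic) | C#C[C@H](O[Si](C)(C)C(C)(C)C)C(C)C
F3 | step 8 | tert-butyldimethyl({4-methyl-1-[(triisopropylsilyl)oxy]pent-1-yn-3-yl}oxy)silane (racemic) | CC(C)[Si](OC#C[C@H](O[Si](C)(C)C(C)(C)C)C(C)C)(C(C)C)C(C)C
F4 | step 8 | analogue of 19 with OSi(i-Pr)3 in place of OMe | CC(C)[Si](Oc1c(Cc2c(OCc3ccc(OC)cc3)c(C)c(CC)oc2=O)c(OCc2ccc(OC)cc2)cc(O)c1[C@H](O[Si](C)(C)C(C)(C)C)C(C)C)(C(C)C)C(C)C
F5 | step 8 | 1,1-dimethylallyl ether of F4 | CC(C)[Si](Oc1c(Cc2c(OCc3ccc(OC)cc3)c(C)c(CC)oc2=O)c(OCc2ccc(OC)cc2)cc(OC(C)(C)C=C)c1[C@H](O[Si](C)(C)C(C)(C)C)C(C)C)(C(C)C)C(C)C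
F6 | step 8 | O-demethyl analogue of 21 (free phenol and free carbinol) | Oc1c(Cc2c(OCc3ccc(OC)cc3)c(C)c(CC)oc2=O)c(OCc2ccc(OC)cc2)cc(OC(C)(C)C=C)c1[C@H](O)C(C)C
F7 | step 4 | 3-[(dimethylamino)methylidene]-6-ethyl-5-methyl-2H-pyran-2,4(3H)-dione | CCC1=C(C)C(=O)C(=CN(C)C)C(=O)O1
F8 | step 4 | 2-[(6-ethyl-4-hydroxy-5-methyl-2-oxo-2H-pyran-3-yl)methylidene]cyclobutane-1,3-dione | O=C1CC(=O)C1=Cc1c(O)c(C)c(CC)oc1=O
F9 | step 9 | 4-O-(2-methylbut-3-yn-2-yl) ether of 19 | COc1c(Cc2c(OCc3ccc(OC)cc3)c(C)c(CC)oc2=O)c(OCc2ccc(OC)cc2)cc(OC(C)(C)C#C)c1[C@H](O[Si](C)(C)C(C)(C)C)C(C)C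
F10 | step 12 | prenylated phenol silyl ether from Claisen shift of 20 | COc1c(Cc2c(OCc3ccc(OC)cc3)c(C)c(CC)oc2=O)c(OCc2ccc(OC)cc2)c(CC=C(C)C)c(O)c1[C@H](O[Si](C)(C)C(C)(C)C)C(C)C
F11 | step 12 | desilylated F10 (phenol and benzylic alcohol) | COc1c(Cc2c(OCc3ccc(OC)cc3)c(C)c(CC)oc2=O)c(OCc2ccc(OC)cc2)c(CC=C(C)C)c(O)c1[C@H](O)C(C)C
F12 | step 13 | desilylated 19 (phenol and benzylic alcohol) | COc1c(Cc2c(OCc3ccc(OC)cc3)c(C)c(CC)oc2=O)c(OCc2ccc(OC)cc2)cc(O)c1[C@H](O)C(C)C
F13 | step 13 | ortho-hydroxyaryl isobutyryl ketone from F12 | COc1c(Cc2c(OCc3ccc(OC)cc3)c(C)c(CC)oc2=O)c(OCc2ccc(OC)cc2)cc(O)c1C(=O)C(C)C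
F14 | step 13 | 3-{[2,4-dihydroxy-6-methoxy-5-(2-methylpropanoyl)phenyl]methyl}-6-ethyl-4-hydroxy-5-methyl-2H-pyran-2-one | CCc1oc(=O)c(Cc2c(O)cc(O)c(C(=O)C(C)C)c2OC)c(O)c1C
A1 | alternative 1 | 1-[2,4-dihydroxy-6-methoxy-3-(3-methylbut-2-en-1-yl)phenyl]-2-methylpropan-1-one | CC(C)C(=O)c1c(O)c(CC=C(C)C)c(O)cc1OC
A2 | alternative 1 | 4-methoxy-3-(2-methylpropanoyl)-6-(4-methylpent-3-en-1-yl)-2H-pyran-2-one | COc1cc(CCC=C(C)C)oc(=O)c1C(=O)C(C)C
A3 | alternative 2 | di-O-acetyl derivative of 25 (both phenols acetylated) | CCc1oc(=O)c(Cc2c(OC(C)=O)c(CC=C(C)C)c(OC(C)=O)c(C(=O)C(C)C)c2OC)c(O)c1C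
A4 | alternative 2 | 2-{[2,4-diacetoxy-6-methoxy-3-(3-methylbut-2-en-1-yl)-5-(2-methylpropanoyl)phenyl]methyl}propanedioyl dichloride | O=C(Cl)C(Cc1c(OC(C)=O)c(CC=C(C)C)c(OC(C)=O)c(C(=O)C(C)C)c1OC)C(=O)Cl
A5 | alternative 3 | bis(methoxymethyl) ether of 25 (both phenols) | CCc1oc(=O)c(Cc2c(OCOC)c(CC=C(C)C)c(OCOC)c(C(=O)C(C)C)c2OC)c(O)c1C
A6 | alternative 3 | methyl (2Z)-3-({3-[2,4-bis(methoxymethoxy)-6-methoxy-3-(3-methylbut-2-en-1-yl)-5-(2-methylpropanoyl)phenyl]propanoyl}oxy)-2-methylpent-2-enoate | CC/C(OC(=O)CCc1c(OCOC)c(CC=C(C)C)c(OCOC)c(C(=O)C(C)C)c1OC)=C(\C)C(=O)OC
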